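Target 25 is the umbelliferone ether (C11–O) of a trans-drimane carrying an axial 3α-angelate and 8α-OH/8β-CH3. The ester and the aryl ether are cut last, which leads back to drimane-3α,8α,11-triol 20.
Feature used: in ring B (C5–C10), C9 (bearing C11) sits between the quaternary, methyl-bearing C10 and the oxygenated C8, which is a cyclohexene retron. Cutting C5–C10 and C8–C9 opens rings B and A together to one chain: dienophile C9=C10 (E, C11 as imide), diene C5=C6–C7=C8–OAc (E,E), tether C1–C4 (C3 ketone, C4 gem-dimethyl).
Rings A and B are therefore formed together in one step (12 to 13, four stereocentres); the coumarin rings are bought.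
After the cycloaddition the C3 ketone is reduced to the axial alcohol at once, before any LiBH4 or LiAlH4 is used. Then imide to C11H2OH, and 8β-acetate to ketone, methylene, α-epoxide and 8α-carbinol.
Triene 12 is assembled from acid 1 (C3–C6), MeLi (C2), E-bromo ester 3 (C1, C10, C9, C11; alkene geometry bought), crotonaldehyde 10 (C7, C8) and oxazolidinone 7.
Key step: step 7

Assumption: drimane numbering is used throughout (also, by anticipation, for the open chains), and bromo ester 3 is used as the pure E isomer (commercial material containing Z isomer is chromatographed first).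

Step 1
Reactants: 1 2,2-dimethylpent-4-enoic acid
Product: 2 3,3-dimethylhex-5-en-2-one
Conditions: MeLi (2.2 equiv), Et2O, 0 °C to rt; inverse quench into ice-water
Reagents that add atoms: methyllithium, [Li]C
Why: Organolithium addition to a lithium carboxylate stops at the dilithium gem-diolate, which is long-lived next to the quaternary carbon, so the methyl ketone (its CH3 is the future C2) should be released only on quenching.

Step 2
Reactants: 2 3,3-dimethylhex-5-en-2-one; 3 ethyl (2E)-4-bromo-3-methylbut-2-enoate
Product: 5 ethyl (2E)-3,7,7-trimethyl-6-oxodeca-2,9-dienoate, via lithium enolate 4 (not isolated)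
Conditions: LiN(i-Pr)2, THF, −78 °C; then 3, DMPU, −78 to −20 °C
Reagents that add atoms: none
Why: SN2 alkylation of a ketone enolate forms C1–C2, because 2 can enolise only towards its methyl group, the primary allylic bromide should react faster than the β,β-disubstituted acceptor carbon, and the E geometry of 3 is carried over untouched, which avoids a poorly selective ketone olefination.

Step 3
Reactants: 5 ethyl (2E)-3,7,7-trimethyl-6-oxodeca-2,9-dienoate
Product: 6 (2E)-3,7,7-trimethyl-6-oxodeca-2,9-dienoic acid
Conditions: LiOH, THF/MeOH/H2O, rt to 40 °C; then 1 M HCl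
Reagents that add atoms: lithium hydroxide, [Li+].[OH-]
Why: Saponification of the conjugated ester by acyl–oxygen cleavage leaves the hindered ketone, the terminal alkene and the trisubstituted E alkene unchanged.

Step 4
Reactants: 6 (2E)-3,7,7-trimethyl-6-oxodeca-2,9-dienoic acid; 7 oxazolidin-2-one
Product: 9 3-[(2E)-3,7,7-trimethyl-6-oxodeca-2,9-dienoyl]oxazolidin-2-one, via mixed pivalic anhydride 8 (not isolated)
Conditions: t-BuCOCl, Et3N, THF, −20 °C; then LiCl, 7, rt
Reagents that add atoms: none
Why: N-acylation of the oxazolidinone through a mixed anhydride under LiCl/Et3N is a mild standard route to enoyl imides, attack occurring at the less hindered enoyl carbonyl without strong base that could deconjugate the alkene.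

Step 5
Reactants: 9 3-[(2E)-3,7,7-trimethyl-6-oxodeca-2,9-dienoyl]oxazolidin-2-one; 10 (E)-but-2-enal (crotonaldehyde)
Product: 11 3-[(2E,9E)-3,7,7-trimethyl-6,11-dioxoundeca-2,9-dienoyl]oxazolidin-2-one
Conditions: 10 (5 equiv), second-generation Hoveyda–Grubbs catalyst RuCl2(H2IMes)(=CH-C6H4-2-O-i-Pr) (3 mol %), CH2Cl2, 40 °C
Reagents that add atoms: none
Why: Olefin cross-metathesis of an unhindered terminal alkene with an excess of an electron-poor enal should give the E-enal (C6=C7–C8HO), while the trisubstituted, electron-poor C9=C10 bond is inert to the ruthenium carbene.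

Step 6
Reactants: 11 3-[(2E,9E)-3,7,7-trimethyl-6,11-dioxoundeca-2,9-dienoyl]oxazolidin-2-one
Product: 12 3-[(2E,8E,10E)-11-acetoxy-3,7,7-trimethyl-6-oxoundeca-2,8,10-trienoyl]oxazolidin-2-one
Conditions: Ac2O, Et3N, DMAP (cat.), CH2Cl2, rt to 40 °C
Reagents that add atoms: acetic anhydride, CC(=O)OC(C)=O
Why: Dienol acetate formation (vinylogous enolisation and O-acylation) works because the γ-protons at C5 of the enal are the only ones an amine base can remove; the s-trans enal and the bulky C4 group should favour the E,E-diene, the minor 10Z isomer is removed by chromatography, and placing this step last spares the sensitive dienyl acetate all acidic and strongly basic steps.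

Step 7
Reactants: 12 3-[(2E,8E,10E)-11-acetoxy-3,7,7-trimethyl-6-oxoundeca-2,8,10-trienoyl]oxazolidin-2-one
Product: 13 3-(8β-acetoxy-3-oxo-12-nordrim-6-en-11-oyl)oxazolidin-2-one (trans-fused; 5α-H, 9α-H, 10β-CH3)
Conditions: [Cu((R,R)-t-Bu-box)](SbF6)2 (20 mol %; from CuCl2, AgSbF6 and 2,2'-isopropylidenebis[(4R)-4-tert-butyl-2-oxazoline]), CH2Cl2, 25 to 40 °C
Reagents that add atoms: none
Why: Proposed new method: the square-planar divalent copper centre binds both imide carbonyls, lowers the LUMO of the s-cis enoyl unit and lets C10 (β-carbon) meet C5 (the diene terminus remote from the acetoxy group, largest HOMO coefficient) in a concerted, asynchronous [4+2] cycloaddition that also joins C9 to C8; the closest known reactions are the copper–bis(oxazoline)-catalysed intramolecular Diels–Alder reaction of β-monosubstituted trienimides and the intermolecular reaction of 1-acetoxybutadiene with the same catalyst, whereas a β,β-disubstituted imide has not been shown to react. Ring B closes as the cyclohexene of the cycloaddition (C6=C7 remains) and ring A closes simultaneously through the four-atom tether C1–C4 folded chair-like (1,7,9-decatriene mode). Suprafacial addition preserves the E geometry, so the C10 methyl and C11 become cis (both β); the outer substituents of the E,E-diene (C4 and OAc) become cis to each other, and the endo placement of the imide puts them on the face of C11, which means trans fusion (5α-H against 10β-CH3) and 8β-OAc. In the square-planar model the (S,S)-ligand covers the Si face of the α-carbon (Re attack, as for acrylimide); C9 of 13 needs Si attack, hence the (R,R)-ligand. The step needs endo over exo selectivity, one dienophile face and sufficient rate: two-point binding of the cationic complex supports the first two, regiochemistry is fixed by the tether and electronically matched, and the C4 gem-dimethyl group with the sp2 C3 compresses the tether. The developing 1,3-diaxial contact of the 4β and C10 methyl groups and the methyl group cis to the bound carbonyl work against the reaction.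

Step 8
Reactants: 13 3-(8β-acetoxy-3-oxo-12-nordrim-6-en-11-oyl)oxazolidin-2-one
Product: 14 3-(8β-acetoxy-3α-hydroxy-12-nordrim-6-en-11-oyl)oxazolidin-2-one
Conditions: K(s-Bu)3BH (1.2 equiv), THF, −78 °C; AcOH quench
Reagents that add atoms: none
Why: Bulky-hydride ketone reduction takes the equatorial trajectory at C3 of the 4,4-dimethyl chair and should give the axial 3α-alcohol, the ketone reacting far faster than imide or acetate at −78 °C, and doing it now ensures that the later small hydrides cannot produce the 3β epimer.

Step 9
Reactants: 14 3-(8β-acetoxy-3α-hydroxy-12-nordrim-6-en-11-oyl)oxazolidin-2-one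
Product: 15 12-nordrim-6-ene-3α,8β,11-triol
Conditions: LiBH4 (excess), MeOH (additive), THF, 0 °C to rt
Reagents that add atoms: none
Why: Borohydride reduction of the N-acyl oxazolidinone gives the primary C11 alcohol and frees the heterocycle, the acetate is reduced off in the same operation, and the weakly basic medium avoids loss of acetic acid across C8–C9.

Step 10
Reactants: 15 12-nordrim-6-ene-3α,8β,11-triol
Product: 16 3α,11-dihydroxy-12-nordrim-6-en-8-one
Conditions: activated MnO2 (excess), CH2Cl2, rt
Reagents that add atoms: none
Why: MnO2 oxidation is selective for the allylic C8 alcohol, so the saturated 3α and primary C11 hydroxyl groups need no protection, the pseudoaxial position of the 8β-OH costing only rate.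

Step 11
Reactants: 16 3α,11-dihydroxy-12-nordrim-6-en-8-one
Product: 17 3α,11-dihydroxy-12-nordriman-8-one
Conditions: H2 (1 atm), Pd/C, EtOAc, rt
Reagents that add atoms: none
Why: Heterogeneous catalytic hydrogenation saturates the conjugated C6=C7 bond under neutral conditions, creates no stereocentre and leaves the equatorial (thermodynamically preferred) C9 substituent in place.

Step 12
Reactants: 17 3α,11-dihydroxy-12-nordriman-8-one
Product: 18 drim-8(12)-ene-3α,11-diol
Conditions: Zn, CH2Br2, TiCl4, THF/CH2Cl2, 0 °C to rt
Reagents that add atoms: dibromomethane, BrCBr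
Why: Takai–Lombardo methylenation uses a non-basic gem-dimetal reagent that tolerates hydroxyl groups as metal alkoxides, so the β-hydroxy ketone should be methylenated (C12) without retro-aldol loss of C11, β-elimination or C9 epimerisation.

Step 13
Reactants: 18 drim-8(12)-ene-3α,11-diol
Product: 19 8α,12-epoxydrimane-3α,11-diol
Conditions: mCPBA, CH2Cl2, 0 °C
Reagents that add atoms: 3-chloroperbenzoic acid, O=C(OO)c1cccc(Cl)c1
Why: Prilezhaev epoxidation of the exocyclic alkene should occur from the α face because the axial C10 methyl group screens the β face, which places the oxygen on the α side of the new C8 stereocentre.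

Step 14
Reactants: 19 8α,12-epoxydrimane-3α,11-diol
Product: 20 drimane-3α,8α,11-triol
Conditions: LiAlH4, THF, 0 °C to reflux
Reagents that add atoms: none
Why: Hydride opening of the epoxide by SN2 attack at the unhindered C12 methylene leaves the C8–O bond intact, giving the equatorial 8α-hydroxyl and axial 8β-methyl group.

Step 15
Reactants: 20 drimane-3α,8α,11-triol; 21 umbelliferone (7-hydroxycoumarin)
Product: 22 7-[(3α,8α-dihydroxydriman-11-yl)oxy]coumarin
Conditions: PPh3, DIAD, THF, 0 °C to rt
Reagents that add atoms: none
Why: Mitsunobu etherification should engage only the primary C11 alcohol, since the axial neopentyl-type C3 alcohol and the tertiary C8 alcohol do not form displaceable oxyphosphonium ions, and the acidic phenol is an ideal partner under conditions that spare the lactone.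

Step 16
Reactants: 22 7-[(3α,8α-dihydroxydriman-11-yl)oxy]coumarin; 23 angelic acid ((2Z)-2-methylbut-2-enoic acid)
Product: 25 7-{[3α-(angeloyloxy)-8α-hydroxydriman-11-yl]oxy}coumarin (target), via mixed trichlorobenzoic anhydride 24 (not isolated)
Conditions: 23, 2,4,6-trichlorobenzoyl chloride, Et3N, toluene, rt; then 22, 80 °C
Reagents that add atoms: none
Why: Yamaguchi-type mixed-anhydride acylation without a nucleophilic catalyst transfers the angeloyl group to the secondary 3α-alcohol (the tertiary 8α-alcohol is inert) with retention at C3, and omitting DMAP suppresses the addition–elimination path that isomerises the Z alkene.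

Compound list
1 | 2,2-dimethylpent-4-enoic acid | C=CCC(C)(C)C(=O)O | starting material
2 | 3,3-dimethylhex-5-en-2-one | CC(=O)C(C)(C)CC=C | intermediate
3 | ethyl (2E)-4-bromo-3-methylbut-2-enoate | CCOC(=O)/C=C(\C)CBr | starting material
4 | lithium 3,3-dimethylhexa-1,5-dien-2-olate (enolate of 2, not isolated) | [Li]OC(=C)C(C)(C)CC=C | intermediate
5 | ethyl (2E)-3,7,7-trimethyl-6-oxodeca-2,9-dienoate | CCOC(=O)/C=C(\C)CCC(=O)C(C)(C)CC=C | intermediate
6 | (2E)-3,7,7-trimethyl-6-oxodeca-2,9-dienoic acid | OC(=O)/C=C(\C)CCC(=O)C(C)(C)CC=C | intermediate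
7 | oxazolidin-2-one | O=C1NCCO1 | starting material
8 | mixed anhydride of 6 and pivalic acid (not isolated) | CC(C)(C)C(=O)OC(=O)/C=C(\C)CCC(=O)C(C)(C)CC=C | intermediate
9 | 3-[(2E)-3,7,7-trimethyl-6-oxodeca-2,9-dienoyl]oxazolidin-2-one | O=C(N1CCOC1=O)/C=C(\C)CCC(=O)C(C)(C)CC=C | intermediate
10 | (E)-but-2-enal (crotonaldehyde) | C/C=C/C=O | starting material
11 | 3-[(2E,9E)-3,7,7-trimethyl-6,11-dioxoundeca-2,9-dienoyl]oxazolidin-2-one | O=C(N1CCOC1=O)/C=C(\C)CCC(=O)C(C)(C)C/C=C/C=O | intermediate
12 | 3-[(2E,8E,10E)-11-acetoxy-3,7,7-trimethyl-6-oxoundeca-2,8,10-trienoyl]oxazolidin-2-one | O=C(N1CCOC1=O)/C=C(\C)CCC(=O)C(C)(C)/C=C/C=C/OC(C)=O | intermediate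
13 | 3-(8β-acetoxy-3-oxo-12-nordrim-6-en-11-oyl)oxazolidin-2-one (5α-H, 9α-H, 10β-CH3) | O=C1CC[C@]2(C)[C@@H](C(=O)N3CCOC3=O)[C@@H](OC(C)=O)C=C[C@H]2C1(C)C | intermediate
14 | 3-(8β-acetoxy-3α-hydroxy-12-nordrim-6-en-11-oyl)oxazolidin-2-one | O[C@@H]1CC[C@]2(C)[C@@H](C(=O)N3CCOC3=O)[C@@H](OC(C)=O)C=C[C@H]2C1(C)C | intermediate
15 | 12-nordrim-6-ene-3α,8β,11-triol | O[C@@H]1CC[C@]2(C)[C@@H](CO)[C@@H](O)C=C[C@H]2C1(C)C | intermediate
16 | 3α,11-dihydroxy-12-nordrim-6-en-8-one | O[C@@H]1CC[C@]2(C)[C@@H](CO)C(=O)C=C[C@H]2C1(C)C | intermediate
17 | 3α,11-dihydroxy-12-nordriman-8-one | O[C@@H]1CC[C@]2(C)[C@@H](CO)C(=O)CC[C@H]2C1(C)C | intermediate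
18 | drim-8(12)-ene-3α,11-diol | O[C@@H]1CC[C@]2(C)[C@@H](CO)C(=C)CC[C@H]2C1(C)C | intermediate
19 | 8α,12-epoxydrimane-3α,11-diol | O[C@@H]1CC[C@]2(C)[C@@H](CO)[C@@]3(CO3)CC[C@H]2C1(C)C | intermediate
20 | drimane-3α,8α,11-triol | O[C@@H]1CC[C@]2(C)[C@@H](CO)[C@](C)(O)CC[C@H]2C1(C)C | intermediate
21 | umbelliferone (7-hydroxycoumarin) | Oc1ccc2ccc(=O)oc2c1 | starting material
22 | 7-[(3α,8α-dihydroxydriman-11-yl)oxy]coumarin | O[C@@H]1CC[C@]2(C)[C@@H](COc3ccc4ccc(=O)oc4c3)[C@](C)(O)CC[C@H]2C1(C)C | intermediate
23 | angelic acid, (2Z)-2-methylbut-2-enoic acid | C/C=C(/C)C(=O)O | starting material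
24 | angelic 2,4,6-trichlorobenzoic anhydride (not isolated) | C/C=C(/C)C(=O)OC(=O)c1c(Cl)cc(Cl)cc1Cl | intermediate
25 | 7-{[3α-(angeloyloxy)-8α-hydroxydriman-11-yl]oxy}coumarin | C/C=C(/C)C(=O)O[C@@H]1CC[C@]2(C)[C@@H](COc3ccc4ccc(=O)oc4c3)[C@](C)(O)CC[C@H]2C1(C)C | target

Total step count: 16
Longest linear sequence: 16 steps (1 to 25)

Steps most likely to fail

1. Step 7.
- What may go wrong: the β,β-disubstituted imide may react too slowly at the copper centre. The C3 ketone or the acetate may compete for the Lewis acid. Acetic acid may be lost across C8–C9 of the adduct. Endo or facial selectivity may erode under the steric load of the forming C5–C10 bond.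
- Fallback: substrate control and heat replace the chiral Lewis acid, using only known reaction types; it sets out from 12 and comes back at 13.
- Corey–Bakshi–Shibata reduction of the tert-alkyl ketone of 12 ((R)-2-methyl-oxazaborolidine, catecholborane, toluene, −78 °C) should give the (6S)-6-hydroxy trienimide F1.
- TBSOTf and 2,6-lutidine (CH2Cl2, 0 °C) convert it into the tert-butyldimethylsilyl ether F2.
- A thermal intramolecular Diels–Alder reaction (toluene, BHT, sealed tube, 130–160 °C) follows. This is a documented way to trans-decalins with an angular methyl group from β-methyl acceptor alkenes. It should give the 3β-silyloxy cycloadduct F3.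
- The bulky C3 substituent takes the equatorial site of the chair-like tether and so selects the diene face. Stereoisomers are removed by chromatography at this stage.
- HF·pyridine (THF, 0 °C) frees the 3β-hydroxy cycloadduct F4, and Dess–Martin periodinane (CH2Cl2, rt) oxidises it to 13.

2. Step 15.
- What may go wrong: displacement at the neopentyl-like C11 oxyphosphonium centre may be slow, leaving room for participation of the neighbouring 8α-hydroxyl group or for consumption of the azodicarboxylate.
- Fallback: it sets out from 20 and comes back at 22, and forms the aryl–oxygen bond instead of the C11–oxygen bond.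
- The method is a Buchwald–Hartwig-type etherification of the primary alcohol of 20 with purchased 7-bromocoumarin ([Pd(allyl)Cl]2, RockPhos, Cs2CO3, toluene, 90 °C).
- No substitution at C11 is needed, and primary alcohols couple in preference to secondary and tertiary ones. This fallback makes no compound outside the list (F0).

3. Step 16.
- What may go wrong: acyl transfer to the hindered axial 3α-hydroxyl group may be sluggish, giving the activated Z-acyl unit time to isomerise to the E form.
- Fallback: it sets out from 22 and comes back at 25, and builds the Z alkene after the acylation.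
- Esterification of 22 with 2-[bis(2,2,2-trifluoroethoxy)phosphoryl]propanoic acid (DCC, DMAP, CH2Cl2, rt) gives the 3α-phosphonopropionate F5.
- Still–Gennari olefination (KN(SiMe3)2, 18-crown-6, THF, −78 °C; then acetaldehyde) should give the Z-trisubstituted ester 25.

Further compounds
F1 | step 7 | 3-[(2E,6S,8E,10E)-11-acetoxy-6-hydroxy-3,7,7-trimethylundeca-2,8,10-trienoyl]oxazolidin-2-one | O=C(N1CCOC1=O)/C=C(\C)CC[C@H](O)C(C)(C)/C=C/C=C/OC(C)=O
F2 | step 7 | 3-[(2E,6S,8E,10E)-11-acetoxy-6-(tert-butyldimethylsilyloxy)-3,7,7-trimethylundeca-2,8,10-trienoyl]oxazolidin-2-one | O=C(N1CCOC1=O)/C=C(\C)CC[C@H](O[Si](C)(C)C(C)(C)C)C(C)(C)/C=C/C=C/OC(C)=O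
F3 | step 7 | 3-[8β-acetoxy-3β-(tert-butyldimethylsilyloxy)-12-nordrim-6-en-11-oyl]oxazolidin-2-one | CC(C)(C)[Si](C)(C)O[C@H]1CC[C@]2(C)[C@@H](C(=O)N3CCOC3=O)[C@@H](OC(C)=O)C=C[C@H]2C1(C)C
F4 | step 7 | 3-(8β-acetoxy-3β-hydroxy-12-nordrim-6-en-11-oyl)oxazolidin-2-one | O[C@H]1CC[C@]2(C)[C@@H](C(=O)N3CCOC3=O)[C@@H](OC(C)=O)C=C[C@H]2C1(C)C
F0 | step 15 | none | none
F5 | step 16 | 7-{[3α-(2-[bis(2,2,2-trifluoroethoxy)phosphoryl]propanoyloxy)-8α-hydroxydriman-11-yl]oxy}coumarin (epimers at the phosphonate carbon) | CC(C(=O)O[C@@H]1CC[C@]2(C)[C@@H](COc3ccc4ccc(=O)oc4c3)[C@](C)(O)CC[C@H]2C1(C)C)P(=O)(OCC(F)(F)F)OCC(F)(F)F
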